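**Retrosynthetic overview**
1. Numbering (cembrane; the target SMILES read left to right is C19=C8, C7, C6, C5, C4(C18), C3(OH), C2, O, C16(=O), C15(=C17), C1, C14, C13(OH), C12(C20), C11, C10, C9, ring O).
2. The last step closes the 13-membered ring C1–C9/O/C12–C14 from a seco precursor that holds only the lactone ring. Two bonds form in one operation: C8–C9 (Nozaki–Hiyama–Kishi addition of the C8 alkenyl iodide to the C9 aldehyde, closing the carbocycle), then O–C12 (the new C9 oxygen opens a 12,13-epoxide, closing the oxolane and with it the 13-membered ring).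
3. Enabling feature: C9 is both the allylic carbinol carbon next to the exocyclic C8=C19 alkene and an oxolane carbon, and the other oxolane carbon C12 carries its oxygen anti to the C13 hydroxyl. This is the pattern left by an alkenyl–aldehyde addition followed by 5-exo opening of a trans-epoxide with inversion at C12.
4. The lactone ring comes first: the C1–C2 bond by indium Barbier union of an α-hydroxy aldehyde (C2–C8, C18, C19; from crotylboration) with a (Z)-2-(bromomethyl)enoate (C1, C9–C17, C20; from carboalumination and vinylalumination), which sets C1 and C2. C12/C13 come from a Shi epoxidation.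
5. Order of ring formation: lactone (step 9), oxirane as a temporary ring (step 10), then in step 12 the carbocycle, the oxolane and the 13-membered oxa-ring.

Key step: step 12

Remark: 2,2-dimethoxyacetaldehyde (sold as an aqueous solution) is taken as the dry monomer, obtained by extraction and distillation before use.

**Route**

Step 1
Reactants: 1 2,2-dimethoxyacetaldehyde; 2 cis-but-2-ene
Product: 5 (2R,3S)-1,1-dimethoxy-3-methylpent-4-en-2-ol, via (Z)-but-2-enylpotassium 3 (not isolated), via (Z)-crotylbis(isopinocampheyl)borane 4 (not isolated)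
Conditions: 2, KOtBu, n-BuLi, THF, −78 to −45 °C; (+)-Ipc2BOMe [from (−)-α-pinene], −78 °C; BF3·OEt2; 1, −78 °C; then NaOH, H2O2
Reagents that add atoms: none
Why: Brown crotylboration through a closed chair transition state, in which the Z crotyl geometry should give the syn C3-hydroxyl/C4-methyl pair and the isopinocampheyl groups from (−)-α-pinene should direct the crotyl group to the Re face of the aldehyde, setting C3 (R) and C4 (S) of the target.

Step 2
Reactants: 5 (2R,3S)-1,1-dimethoxy-3-methylpent-4-en-2-ol; 6 2,3-dibromoprop-1-ene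
Product: 8 (2R,3S)-7-bromo-1,1-dimethoxy-3-methyloct-7-en-2-ol, via B-alkyl-9-BBN 7 (not isolated)
Conditions: 9-BBN dimer (excess), THF, 0 °C to rt; then 6, CuOAc (cat.), KOtBu, THF, rt
Reagents that add atoms: none
Why: Anti-Markovnikov hydroboration of the terminal alkene (the hydroxyl is held as its 9-BBN borinate) followed by copper-catalysed allyl–alkyl coupling of the alkylborate with the allylic bromide of 6 should install C7, C8 and C19 and leave the alkenyl bromide and both stereocenters untouched.

Step 3
Reactants: 8 (2R,3S)-7-bromo-1,1-dimethoxy-3-methyloct-7-en-2-ol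
Product: 9 (2R,3S)-7-iodo-1,1-dimethoxy-3-methyloct-7-en-2-ol
Conditions: NaI, CuI (cat.), trans-N,N′-dimethylcyclohexane-1,2-diamine (cat.), 1,4-dioxane, 110 °C
Reagents that add atoms: sodium iodide [Na+].[I-]
Why: Copper-catalysed halogen exchange (Finkelstein-type reaction of an alkenyl bromide) should give the alkenyl iodide that undergoes oxidative addition more readily in step 12.

Step 4
Reactants: 10 pent-4-yn-1-ol
Product: 11 tert-butyldimethyl(pent-4-yn-1-yloxy)silane
Conditions: TBSCl, imidazole, DMF, rt
Reagents that add atoms: tert-butyldimethylsilyl chloride CC(C)(C)[Si](C)(C)Cl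
Why: Standard silylation of a primary alcohol, masking the future C9 oxygen until step 11.

Step 5
Reactants: 11 tert-butyldimethyl(pent-4-yn-1-yloxy)silane
Product: 14 (3E)-7-[(tert-butyldimethylsilyl)oxy]-4-methylhept-3-en-1-ol, via alkenyldimethylalane 12 (not isolated), via lithium alkenylaluminate 13 (not isolated)
Conditions: AlMe3, Cp2ZrCl2 (cat.), CH2Cl2, 0 °C to rt; n-BuLi, hexane/THF, −78 °C; ethylene oxide, −78 to 0 °C; aq. potassium sodium tartrate
Reagents that add atoms: trimethylaluminium C[Al](C)C; ethylene oxide C1CO1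
Why: Negishi zirconium-catalysed carboalumination adds methyl and aluminium syn across the alkyne (methyl to the internal carbon), and the derived alkenylaluminate opens ethylene oxide with retention of geometry, which should fix the E C12=C13 alkene with C20, C14 and C1 in place.

Step 6
Reactants: 14 (3E)-7-[(tert-butyldimethylsilyl)oxy]-4-methylhept-3-en-1-ol
Product: 15 (3E)-7-[(tert-butyldimethylsilyl)oxy]-4-methylhept-3-enal
Conditions: Dess–Martin periodinane, pyridine, CH2Cl2, 0 °C; crude product used at once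
Reagents that add atoms: none
Why: Dess–Martin oxidation under buffered, non-basic conditions should give the β,γ-unsaturated aldehyde without migration of the alkene into conjugation.

Step 7
Reactants: 15 (3E)-7-[(tert-butyldimethylsilyl)oxy]-4-methylhept-3-enal; 16 methyl propiolate
Product: 18 methyl (5E)-9-[(tert-butyldimethylsilyl)oxy]-3-hydroxy-6-methyl-2-methylidenenon-5-enoate (racemic at C3), via [1-(methoxycarbonyl)vinyl]diisobutylalane 17 (not isolated)
Conditions: 16, DIBAL-H, N-methylmorpholine N-oxide, THF, 0 °C; then 15, 0 °C to rt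
Reagents that add atoms: none
Why: Vinylalumination (hydroalumination of the propiolate to an α-aluminoacrylate that adds to the aldehyde) should give the Morita–Baylis–Hillman-type adduct without the amine base that could isomerise the skipped enal, and the racemic carbinol center is removed in step 8.

Step 8
Reactants: 18 methyl (5E)-9-[(tert-butyldimethylsilyl)oxy]-3-hydroxy-6-methyl-2-methylidenenon-5-enoate
Product: 19 methyl (2Z,5E)-2-(bromomethyl)-9-[(tert-butyldimethylsilyl)oxy]-6-methylnona-2,5-dienoate
Conditions: NBS, Me2S, CH2Cl2, 0 °C to rt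
Reagents that add atoms: N-bromosuccinimide O=C1CCC(=O)N1Br
Why: Bromination of the Morita–Baylis–Hillman alcohol with the NBS–Me2S reagent (Corey–Kim-type activation) proceeds with allylic transposition (SN2′) and should give the thermodynamically preferred (2Z)-2-(bromomethyl)enoate.

Step 9
Reactants: 9 (2R,3S)-7-iodo-1,1-dimethoxy-3-methyloct-7-en-2-ol; 19 methyl (2Z,5E)-2-(bromomethyl)-9-[(tert-butyldimethylsilyl)oxy]-6-methylnona-2,5-dienoate
Product: 22 (4S,5R)-5-[(1R,2S)-1-hydroxy-6-iodo-2-methylhept-6-en-1-yl]-4-[(2E)-6-{[tert-butyl(dimethyl)silyl]oxy}-3-methylhex-2-en-1-yl]-3-methylideneoxolan-2-one, via α-hydroxy aldehyde 20 (not isolated), via dihydroxy ester 21 (not isolated)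
Conditions: 9, Amberlyst-15 (H+ form), THF/H2O, 50 °C, filter; then 19, indium powder, THF/H2O, rt; then CSA (cat.), CH2Cl2, rt
Reagents that add atoms: water O
Why: Indium-mediated Barbier allylation in water, in which the allylindium reagent adds at its substituted γ-carbon through a chair transition state (Z geometry giving the syn C1/C2 pair) while the free C3 hydroxyl chelates indium together with the carbonyl oxygen so that attack comes anti to the C4 branch (syn C2/C3), after which acid should close the five-membered cis-lactone through the C2 hydroxyl with loss of methanol.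

Step 10
Reactants: 22 (the lactone of step 9)
Product: 23 (4S,5R)-4-{[(2R,3R)-3-(3-{[tert-butyl(dimethyl)silyl]oxy}propyl)-3-methyloxiran-2-yl]methyl}-5-[(1R,2S)-1-hydroxy-6-iodo-2-methylhept-6-en-1-yl]-3-methylideneoxolan-2-one
Conditions: D-fructose-derived ketone (1,2:4,5-di-O-isopropylidene-β-D-erythro-2,3-hexodiulo-2,6-pyranose, cat.), Oxone (2KHSO5·KHSO4·K2SO4), K2CO3, Bu4NHSO4, Na2B4O7/Na2EDTA buffer, MeCN/CH2(OMe)2, 0 °C
Reagents that add atoms: potassium peroxymonosulfate (active component of Oxone) [K+].OOS(=O)(=O)[O-]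
Why: Shi asymmetric epoxidation, in which the chiral dioxirane should attack only the electron-rich trisubstituted C12=C13 alkene through the spiro transition state and give the (12R,13R)-epoxide under reagent control, the alkenyl iodide and the electron-poor methylidene lactone being far less reactive.

Step 11
Reactants: 23 (the epoxide of step 10)
Product: 25 3-[(2R,3R)-3-({(2R,3S)-2-[(1R,2S)-1-hydroxy-6-iodo-2-methylhept-6-en-1-yl]-4-methylidene-5-oxooxolan-3-yl}methyl)-2-methyloxiran-2-yl]propanal, via epoxy diol 24 (not isolated)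
Conditions: TBAF, THF, 0 °C, pH 7 phosphate work-up, no chromatography; then [Cu(MeCN)4]OTf (cat.), 2,2′-bipyridine, TEMPO (cat.), N-methylimidazole, air, MeCN, rt
Reagents that add atoms: none
Why: Fluoride cleaves the primary silyl ether without acid, and the copper/TEMPO aerobic oxidation should convert only the primary alcohol (not the secondary C3 alcohol) into the C9 aldehyde under conditions that leave the epoxide closed.

Step 12
Reactants: 25 (the epoxy aldehyde of step 11)
Product: 27 uprolide D, via macrocyclic epoxy alcohol 26 (not isolated)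
Conditions: CrCl2, (S)-N-[2-(4-isopropyl-4,5-dihydro-1,3-oxazol-2-yl)-6-methylphenyl]methanesulfonamide, Et3N, NiCl2 (cat.), THF, rt, slow addition of 25 to 2 mM; aq. Na2EDTA work-up; then PPTS (cat.), CH2Cl2, 0 °C to rt, on the crude product
Reagents that add atoms: none
Why: Nozaki–Hiyama–Kishi reaction run as a macrocyclisation and telescoped with an epoxy alcohol closure: zerovalent nickel (from NiCl2 and CrCl2) inserts into the C8–I bond, transmetalation gives an alkenyl species of trivalent chromium that adds to the C9 aldehyde, and the C9 oxygen so created opens the 12,13-epoxide when crude 26 meets PPTS. The closest known reactions are ligand-controlled Ni/Cr couplings of 2-iodoalk-1-enes with aldehydes, including macrocyclic cases and cases in which the new alkoxide goes on to close a cyclic ether, and acid-catalysed 5-exo closures of 4,5-epoxy alcohols to oxolanes. Ring closures: C8–C9 bond formation is a 14-exo-trig addition to the carbonyl group that closes the carbocycle, and O–C12 bond formation is a 5-exo-tet epoxide opening that closes the oxolane and, by bridging C9 and C12, the 13-membered ring C1–C9/O/C12–C14. Stereocenters: C9 is new and is set to R by the chiral sulfonamide ligand on chromium, whose enantiomer is chosen to deliver the alkenyl group to the Si face of the aldehyde (the S ligand is the one proposed); C12 is inverted stereospecifically (12R in the epoxide, 12S in the ether) and C13 keeps its C–O bond, so both follow from the epoxide of step 10. Selectivity needed: aldehyde over lactone, epoxide and free C3 hydroxyl (secured by the low basicity and aldehyde selectivity of organochromium reagents), attack at C12 and not at C13 (five- against six-membered transition state and the tertiary carbon that better carries positive charge under acid), and ring closure over oligomerisation (2 mM, slow addition, and a chain pre-bent by the cis-lactone and the trans-epoxide). The 9R alcohol places its oxygen on the face of the forming oxolane that gives the cis relationship of the C8 and C13 branches found in 27.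

**Compound list**

1 | 2,2-dimethoxyacetaldehyde | COC(OC)C=O | starting material
2 | cis-but-2-ene | C/C=C\C | starting material
3 | (Z)-but-2-enylpotassium | [K+].[CH2-]/C=C\C | intermediate
4 | (Z)-crotylbis(isopinocampheyl)borane, Ipc groups from (−)-α-pinene | C/C=C\CB([C@H]1C[C@H]2C[C@@H]([C@@H]1C)C2(C)C)[C@H]1C[C@H]2C[C@@H]([C@@H]1C)C2(C)C | intermediate
5 | (2R,3S)-1,1-dimethoxy-3-methylpent-4-en-2-ol | C=C[C@H](C)[C@@H](O)C(OC)OC | intermediate
6 | 2,3-dibromoprop-1-ene | C=C(Br)CBr | starting material
7 | B-alkyl-9-BBN from 5, 9-[(3S,4R)-4-(9-borabicyclo[3.3.1]nonan-9-yloxy)-5,5-dimethoxy-3-methylpentyl]-9-borabicyclo[3.3.1]nonane | COC(OC)[C@H](OB1C2CCCC1CCC2)[C@@H](C)CCB1C2CCCC1CCC2 | intermediate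
8 | (2R,3S)-7-bromo-1,1-dimethoxy-3-methyloct-7-en-2-ol | C=C(Br)CCC[C@H](C)[C@@H](O)C(OC)OC | intermediate
9 | (2R,3S)-7-iodo-1,1-dimethoxy-3-methyloct-7-en-2-ol | C=C(I)CCC[C@H](C)[C@@H](O)C(OC)OC | intermediate
10 | pent-4-yn-1-ol | C#CCCCO | starting material
11 | tert-butyldimethyl(pent-4-yn-1-yloxy)silane | C#CCCCO[Si](C)(C)C(C)(C)C | intermediate
12 | (E)-{5-[(tert-butyldimethylsilyl)oxy]-2-methylpent-1-en-1-yl}dimethylalane | C[Al](C)/C=C(\C)CCCO[Si](C)(C)C(C)(C)C | intermediate
13 | lithium butyl{(E)-5-[(tert-butyldimethylsilyl)oxy]-2-methylpent-1-en-1-yl}dimethylaluminate | [Li+].CCCC[Al-](C)(C)/C=C(\C)CCCO[Si](C)(C)C(C)(C)C | intermediate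
14 | (3E)-7-[(tert-butyldimethylsilyl)oxy]-4-methylhept-3-en-1-ol | OCC/C=C(\C)CCCO[Si](C)(C)C(C)(C)C | intermediate
15 | (3E)-7-[(tert-butyldimethylsilyl)oxy]-4-methylhept-3-enal | O=CC/C=C(\C)CCCO[Si](C)(C)C(C)(C)C | intermediate
16 | methyl propiolate | C#CC(=O)OC | starting material
17 | [1-(methoxycarbonyl)vinyl]diisobutylalane | C=C(C(=O)OC)[Al](CC(C)C)CC(C)C | intermediate
18 | methyl (5E)-9-[(tert-butyldimethylsilyl)oxy]-3-hydroxy-6-methyl-2-methylidenenon-5-enoate (racemic at C3) | C=C(C(=O)OC)C(O)C/C=C(\C)CCCO[Si](C)(C)C(C)(C)C | intermediate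
19 | methyl (2Z,5E)-2-(bromomethyl)-9-[(tert-butyldimethylsilyl)oxy]-6-methylnona-2,5-dienoate | COC(=O)/C(CBr)=C/C/C=C(\C)CCCO[Si](C)(C)C(C)(C)C | intermediate
20 | (2R,3S)-2-hydroxy-7-iodo-3-methyloct-7-enal | C=C(I)CCC[C@H](C)[C@@H](O)C=O | intermediate
21 | methyl (3S,4R,5R,6S)-3-[(2E)-6-{[tert-butyl(dimethyl)silyl]oxy}-3-methylhex-2-en-1-yl]-4,5-dihydroxy-10-iodo-6-methyl-2-methylideneundec-10-enoate | C=C(I)CCC[C@H](C)[C@@H](O)[C@H](O)[C@@H](C/C=C(\C)CCCO[Si](C)(C)C(C)(C)C)C(=C)C(=O)OC | intermediate
22 | (4S,5R)-5-[(1R,2S)-1-hydroxy-6-iodo-2-methylhept-6-en-1-yl]-4-[(2E)-6-{[tert-butyl(dimethyl)silyl]oxy}-3-methylhex-2-en-1-yl]-3-methylideneoxolan-2-one | C=C(I)CCC[C@H](C)[C@@H](O)[C@@H]1OC(=O)C(=C)[C@@H]1C/C=C(\C)CCCO[Si](C)(C)C(C)(C)C | intermediate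
23 | (4S,5R)-4-{[(2R,3R)-3-(3-{[tert-butyl(dimethyl)silyl]oxy}propyl)-3-methyloxiran-2-yl]methyl}-5-[(1R,2S)-1-hydroxy-6-iodo-2-methylhept-6-en-1-yl]-3-methylideneoxolan-2-one | C=C(I)CCC[C@H](C)[C@@H](O)[C@@H]1OC(=O)C(=C)[C@@H]1C[C@H]2O[C@]2(C)CCCO[Si](C)(C)C(C)(C)C | intermediate
24 | (4S,5R)-5-[(1R,2S)-1-hydroxy-6-iodo-2-methylhept-6-en-1-yl]-4-{[(2R,3R)-3-(3-hydroxypropyl)-3-methyloxiran-2-yl]methyl}-3-methylideneoxolan-2-one | C=C(I)CCC[C@H](C)[C@@H](O)[C@@H]1OC(=O)C(=C)[C@@H]1C[C@H]2O[C@]2(C)CCCO | intermediate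
25 | 3-[(2R,3R)-3-({(2R,3S)-2-[(1R,2S)-1-hydroxy-6-iodo-2-methylhept-6-en-1-yl]-4-methylidene-5-oxooxolan-3-yl}methyl)-2-methyloxiran-2-yl]propanal | C=C(I)CCC[C@H](C)[C@@H](O)[C@@H]1OC(=O)C(=C)[C@@H]1C[C@H]2O[C@]2(C)CCC=O | intermediate
26 | (1S,2R,3R,4S,9R,12R,13R)-12,13-epoxy-3,9-dihydroxycembra-8(19),15(17)-dien-16,2-olide (14-membered carbocycle) | C=C1CCC[C@H](C)[C@@H](O)[C@@H]2OC(=O)C(=C)[C@@H]2C[C@H]3O[C@]3(C)CC[C@H]1O | intermediate
27 | uprolide D, (1S,2R,3R,4S,9R,12S,13R)-9,12-epoxy-3,13-dihydroxycembra-8(19),15(17)-dien-16,2-olide | C=C1CCC[C@H](C)[C@@H](O)[C@@H]2OC(=O)C(=C)[C@@H]2C[C@@H](O)[C@]2(C)CC[C@H]1O2 | target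

**Summary**

Total step count: 12.
Longest linear sequence: 9 steps (pent-4-yn-1-ol 10 to 27, steps 4 to 12); the western branch joins after 3 steps.

Steps most likely to fail:

Step 12. What may go wrong: the alkenylchromium reagent may add to the wrong face of the C9 aldehyde inside the forming ring (loss of ligand control), which would carry through to the trans-oxolane; slow closure may also let oligomers form. Fallback (C9 set by reagent-controlled reduction instead of by the addition): starting from 25, the ring is closed with ligand-free CrCl2/NiCl2 (cat.) in DMSO at high dilution, and the epoxy alcohols are isolated without acid as 26 together with its (9S)-epimer F1. The mixture is oxidised at the allylic position only with MnO2 to the macrocyclic enone F2. Corey–Bakshi–Shibata reduction ((S)-1-methyl-3,3-diphenyltetrahydro-1H,3H-pyrrolo[1,2-c][1,3,2]oxazaborole, BH3·SMe2, low temperature; the alkenyl group acting as the large substituent) should return the route at 26, which is closed with PPTS to 27.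

Step 9. What may go wrong: non-chelated (Felkin-type) addition may compete, or the free α-hydroxy aldehyde may epimerise at C3 during acetal hydrolysis, eroding the C2/C3 relationship; acyl migration to the six-membered lactone through the C3 oxygen is a further drain. Fallback (Lewis-acid chelation control with an allylstannane instead of the aqueous Barbier reaction): from 9, the hydroxyl is etherified with 4-methoxybenzyl chloride (NaH, DMF) to the acetal F3, which is hydrolysed to the α-alkoxy aldehyde F4. Bromide 19 is converted with Bu3SnLi/CuBr·SMe2 into the allylstannane F5. MgBr2·OEt2-mediated addition of F5 to F4 through the five-membered magnesium chelate should give the hydroxy ester F6, which lactonises (CSA) to the lactone F7. Oxidative removal of the 4-methoxybenzyl group (DDQ, pH 7 buffer) returns the route at 22.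

Step 11. What may go wrong: the liberated C9 hydroxyl may close onto the 12,13-epoxide before it is oxidised (an oxolane without the C9 carbonyl), or fluoride may attack the methylidene lactone. Fallback (epoxide introduced only after ring closure): from 22, desilylation gives the diol F8, copper/TEMPO aerobic oxidation the aldehyde F9, and the ligand-controlled Ni/Cr ring closure the 14-membered (9R)-allylic alcohol F10. Shi epoxidation of its only trisubstituted alkene should then give 26, at which the route is rejoined and which closes with PPTS to 27.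

**Further compounds**

F1 | step 12 | (1S,2R,3R,4S,9S,12R,13R)-12,13-epoxy-3,9-dihydroxycembra-8(19),15(17)-dien-16,2-olide (C9 epimer of 26) | C=C1CCC[C@H](C)[C@@H](O)[C@@H]2OC(=O)C(=C)[C@@H]2C[C@H]3O[C@]3(C)CC[C@@H]1O
F2 | step 12 | (1S,2R,3R,4S,12R,13R)-12,13-epoxy-3-hydroxy-9-oxocembra-8(19),15(17)-dien-16,2-olide (macrocyclic enone) | C=C1CCC[C@H](C)[C@@H](O)[C@@H]2OC(=O)C(=C)[C@@H]2C[C@H]3O[C@]3(C)CCC1=O
F3 | step 9 | (2R,3S)-7-iodo-1,1-dimethoxy-2-[(4-methoxyphenyl)methoxy]-3-methyloct-7-ene | C=C(I)CCC[C@H](C)[C@@H](OCc1ccc(OC)cc1)C(OC)OC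
F4 | step 9 | (2R,3S)-7-iodo-2-[(4-methoxyphenyl)methoxy]-3-methyloct-7-enal | C=C(I)CCC[C@H](C)[C@@H](OCc1ccc(OC)cc1)C=O
F5 | step 9 | methyl (2Z,5E)-9-[(tert-butyldimethylsilyl)oxy]-6-methyl-2-[(tributylstannyl)methyl]nona-2,5-dienoate | COC(=O)/C(C[Sn](CCCC)(CCCC)CCCC)=C/C/C=C(\C)CCCO[Si](C)(C)C(C)(C)C
F6 | step 9 | methyl (3S,4R,5R,6S)-3-[(2E)-6-{[tert-butyl(dimethyl)silyl]oxy}-3-methylhex-2-en-1-yl]-4-hydroxy-10-iodo-5-[(4-methoxyphenyl)methoxy]-6-methyl-2-methylideneundec-10-enoate | C=C(I)CCC[C@H](C)[C@@H](OCc1ccc(OC)cc1)[C@H](O)[C@@H](C/C=C(\C)CCCO[Si](C)(C)C(C)(C)C)C(=C)C(=O)OC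
F7 | step 9 | (4S,5R)-5-{(1R,2S)-6-iodo-1-[(4-methoxyphenyl)methoxy]-2-methylhept-6-en-1-yl}-4-[(2E)-6-{[tert-butyl(dimethyl)silyl]oxy}-3-methylhex-2-en-1-yl]-3-methylideneoxolan-2-one | C=C(I)CCC[C@H](C)[C@@H](OCc1ccc(OC)cc1)[C@@H]1OC(=O)C(=C)[C@@H]1C/C=C(\C)CCCO[Si](C)(C)C(C)(C)C
F8 | step 11 | (4S,5R)-5-[(1R,2S)-1-hydroxy-6-iodo-2-methylhept-6-en-1-yl]-4-[(2E)-6-hydroxy-3-methylhex-2-en-1-yl]-3-methylideneoxolan-2-one | C=C(I)CCC[C@H](C)[C@@H](O)[C@@H]1OC(=O)C(=C)[C@@H]1C/C=C(\C)CCCO
F9 | step 11 | (4E)-6-{(2R,3S)-2-[(1R,2S)-1-hydroxy-6-iodo-2-methylhept-6-en-1-yl]-4-methylidene-5-oxooxolan-3-yl}-4-methylhex-4-enal | C=C(I)CCC[C@H](C)[C@@H](O)[C@@H]1OC(=O)C(=C)[C@@H]1C/C=C(\C)CCC=O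
F10 | step 11 | (1S,2R,3R,4S,9R,12E)-3,9-dihydroxycembra-8(19),12,15(17)-trien-16,2-olide | C=C1CCC[C@H](C)[C@@H](O)[C@@H]2OC(=O)C(=C)[C@@H]2C/C=C(\C)CC[C@H]1O
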